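At early times the flask holds no dissolved substrate, so the partner waits for it while it decomposes and slips into the dormant form.

solid substrate 0.50 mM; partner 0.500 mM; time 40 s

- amount of target and solid product together at 40 s, in percent of the solid substrate charged
- the change that raises the amount of target and solid product together at 40 s, in percent of the solid substrate charged most ("none" if none brings more than 2 percentage points) (Thursday's / Monday's / Tuesday's / Wednesday's / none)
- amount of target and solid product together at 40 s, in percent of the solid substrate charged, after Tuesday's

    partner → decomposed reagent (k1 = 0.044 /s)
    solid product ⇌ target, rate k2*(cs2 - [target]) while solid is left; crystals form when [target] > cs2 (cs2 = 0.045 mM, k2 = 12 /s)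
    partner ⇌ dormant form (K3 = 2.0, k3 = 0.053 /s)
    solid substrate ⇌ dissolved substrate, rate k4*(cs4 - [dissolved substrate]) while solid is left; crystals form when [dissolved substrate] > cs4 (cs4 = 0.29 mM, k4 = 0.20 /s)
    dissolved substrate + partner → target (k5 = 1500 /M/s)
    2 solid substrate → self-condensation product (k6 = 0.28 /M/s)

At its charge the partner takes up dissolved substrate with a half-life of 0.92 s, which is shorter than the time the solid needs to feed one charge of partner. As a rough reckoning I leave the uptake out and count turnovers against that feed time, although its half-life holds at the partner's charge and grows as the partner falls. The loss turnovers per feed are the partner's loss rate constant, forward steps only, times that feed time.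

feed rate, dissolution coefficient times solubility: 0.0580 mM/s

feed time: 8.62 s

loss constant, decomposition plus parking: 0.0970 /s

loss turnovers per feed: 0.836

An average partner waits half the feed time, so I take as survivors the exponential of minus half the count:

surviving share: 65.8%

yield, with the partner as limiting reagent: 65.8%

With Tuesday's charge, the survivors exceed the substrate, so my yield stops at the whole charge: 100%. Monday's and Thursday's each halve the count, and Wednesday's does not touch it, since the target's low solubility makes no difference. My choice is Tuesday's.

A neighbouring flask differs by holding 1.2 mM of solid substrate. That charge is not in the count, so I expect the same target concentration in both flasks, but a smaller percentage in the neighbour.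

The forecast gives 65% (59% to 71%), Tuesday's, and 96% (91% to 99%), holding that “Doubling the partner leaves enough to consume nearly all the substrate”. For Tuesday's, my figure is higher than the forecast's.

The simulation gives 65.1%, Tuesday's with a gain of 33 percentage points, and 98.0%.

At 5.50 s, the partner's half-life by reaction with dissolved substrate is 4.7 s, shorter than the 13 s of its forward step into the dormant form. At 40.0 s, this flask holds 0.115 mM of decomposed reagent and 0.0557 mM of dormant form, with 0.87% of the partner left. The forecast would fail if a run moved the partner charge well past 0.455 mM or 0.547 mM, where the yield has shifted 5 points. In the neighbouring flask, the unchanged count of 0.836 gives 27.4%. The computed yield there is 27.4%, with 48.0% still solid substrate.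

The constants used here were chosen freely; no experiment stands behind them.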